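The plan
- **Locants:** ring C1 (CH–O-isovaleryl), C2 (C=O), C3 (CMe) and C4 (CH) of the ring oxirane, C5 (CH2), C6 (CH). Chain C7 (oxirane C), C8 (oxirane CH2), C9 (C=O), C10=C11 (E), C12 (CMe2OH). "Top" is the ring face that carries C7. The target is (1S,3S,4S,6R,7R).
- **Enabling feature:** C1 and C4 both bear oxygen and face each other 1,4 across the carbocycle with C2–C3(Me) between them, and C6, next to C1, carries a carbon branch anti to the C1 oxygen. This is the footprint of an endo 7-oxanorbornene, so the ring is cut at C1–C6 and C4–C5 into 3-methylfuran and an acrylimide.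
- **Retrosynthetic cuts, in order:** the C1–O acyl bond, C9–C10, the C–O bonds of both oxiranes, C7–C9, re-closure of C4–O to the bridge, C7–C8, and finally C1–C6 with C4–C5.
- **Forward:** the [4+2] closes the only carbocycle as an oxanorbornene. C7 gains C8 and becomes a vinyl triflate. Hydroboration–oxidation gives the C2 ketone, and β-elimination opens the bridge so that O stays on C1 and C3=C4 appears. C9 is then coupled on, the chain oxirane and then the ring oxirane are closed, C10–C12 is added to a C9 aldehyde, and the ester goes on last.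
- **Stereochemistry:** C1 and C6 (and the transient C4) come from the chiral copper catalyst plus the endo rule. C7 comes from L-(+)-tartrate (reagent control). C3/C4 come from a temporary top-face C2 hydroxyl (axial hydride delivery) that directs the epoxidation. C10=C11 comes from syn-hydrozirconation.
- **Design rule:** from step 5 on C7 is never a carbonyl carbon, so once the bridge is open no intermediate has a C1 leaving group β to a chain carbonyl.

Key step: step 2

Assumption: the copper catalyst is taken to induce the same sense with 3-methylfuran as with furan itself, where the (S,S)-ligand gives the (1S,2S,4S) endo adduct; the (R,R)-ligand is therefore specified.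

Step 1
Reactants: 1 2-oxazolidinone; 2 acryloyl chloride
Product: 4 3-acryloyl-1,3-oxazolidin-2-one, via bromomagnesium oxazolidinonate 3 (not isolated)
Conditions: MeMgBr (1.0 equiv), THF, 0 °C; then 2 (1.1 equiv), −78 °C → 0 °C
Reagents that add atoms: none
Why: N-acylation of a metalated carbamate by an acid chloride, in which the soft magnesium salt is acylated at nitrogen without starting anionic polymerisation of the acrylate.

Step 2
Reactants: 4 3-acryloyl-1,3-oxazolidin-2-one; 5 3-methylfuran
Product: 6 3-[(1R,2R,4R)-5-methyl-7-oxabicyclo[2.2.1]hept-5-ene-2-carbonyl]-1,3-oxazolidin-2-one (endo; O-bridge on C1 and C4; Me on C3; acyl carbon C7 on C6 anti to the bridge)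
Conditions: [Cu((R,R)-t-Bu-box)](SbF6)2 (10 mol %, from CuCl2, AgSbF6 and 2,2'-(propane-2,2-diyl)bis[(4R)-4-tert-butyl-4,5-dihydrooxazole]), 5 (5 equiv), CH2Cl2, −78 °C; cold filtration through silica gel; recrystallisation
Reagents that add atoms: none
Why: The imide binds divalent copper through both carbonyl oxygens in a square-planar chelate with the acryloyl unit s-cis, and the furan adds suprafacially in a concerted but asynchronous normal-demand [4+2] cycloaddition, the closest known reaction being the same catalyst and dienophile with unsubstituted furan. The six-membered carbocycle C1–C6 closes in one intermolecular [4π+2π] event that forms C4–C5 and C1–C6 together, the furan oxygen ending as the C1–O–C4 bridge. C6 is set by the tert-butyl groups of the (R,R)-ligand, which leave only one face of the bound acrylimide open, and C1 and C4 follow from the endo transition state, which places the acyl group anti to the oxygen bridge. Regioselectivity is required and comes from the methyl group, which makes the neighbouring furan α-carbon (future C4) the most nucleophilic terminus, so that this carbon leads bond formation to the electrophilic acrylate β-carbon (C5) and the C3-methyl/C6-acyl "para" isomer results. Because the adduct can revert, the reaction is held at −78 °C and the catalyst removed cold, which should keep the kinetic endo product enantioenriched, and minor exo or regioisomeric adducts should be removable by crystallisation.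

Step 3
Reactants: 6 endo imide
Product: 7 (1R,2R,4R)-N-methoxy-N,5-dimethyl-7-oxabicyclo[2.2.1]hept-5-ene-2-carboxamide
Conditions: MeONHMe·HCl, AlMe3, CH2Cl2, −15 °C → 0 °C; aq. potassium sodium tartrate
Reagents that add atoms: N,O-dimethylhydroxylamine hydrochloride, CNOC.Cl
Why: Weinreb amide formation by aluminium-amide transamination attacks only the exocyclic imide carbonyl and is non-basic, so the C6–H next to the carbonyl is not removed and neither epimerisation nor β-elimination of the C1–O bridge should intervene.

Step 4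
Reactants: 7 Weinreb amide
Product: 9 1-[(1R,2R,4R)-5-methyl-7-oxabicyclo[2.2.1]hept-5-en-2-yl]ethan-1-one, via magnesium hemiaminal chelate 8 (not isolated)
Conditions: MeMgBr (1.3 equiv), THF, −78 °C → 0 °C; cold water/pH 7 buffer
Reagents that add atoms: methylmagnesium bromide, C[Mg]Br
Why: Weinreb ketone synthesis, in which the chelated tetrahedral adduct 8 survives until the cold aqueous quench, so that exactly one methyl group (C8) is delivered to C7 and the endo ketone never meets excess base.

Step 5
Reactants: 9 methyl ketone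
Product: 11 1-[(1R,2R,4R)-5-methyl-7-oxabicyclo[2.2.1]hept-5-en-2-yl]ethenyl trifluoromethanesulfonate, via terminal potassium enolate 10 (not isolated)
Conditions: 9 added to KN(SiMe3)2 (1.1 equiv), THF, −78 °C; N-(5-chloro-2-pyridyl)triflimide, −78 °C
Reagents that add atoms: N-(5-chloropyridin-2-yl)bis(trifluoromethanesulfonyl)imide, O=S(=O)(N(c1ccc(Cl)cn1)S(=O)(=O)C(F)(F)F)C(F)(F)F
Why: Kinetic enolate formation and O-sulfonylation (enol triflate synthesis), in which the hindered amide base removes a methyl proton of the methyl sec-alkyl ketone far faster than the tertiary C6–H and the highly reactive pyridyl triflimide traps enolate 10 at −78 °C before proton exchange could produce the C6 enolate that would expel the bridge oxygen.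

Step 6
Reactants: 11 enol triflate
Product: 13 1-[(1S,2R,4R,5R,6R)-6-hydroxy-5-methyl-7-oxabicyclo[2.2.1]heptan-2-yl]ethenyl trifluoromethanesulfonate (C2 exo-OH; C3 endo-Me), via B-alkyl-9-BBN adduct 12 (not isolated)
Conditions: 9-BBN, THF, 0 °C → rt; then 30 % H2O2, aq. NaOH, 0 °C
Reagents that add atoms: hydrogen peroxide, OO
Why: Hydroboration–oxidation, in which the strained, electron-rich C2=C3 bond adds 9-BBN syn from the open exo face with boron on the less substituted C2 while the triflate-deactivated C7=C8 bond stays inert, and oxidation with retention gives the exo C2 alcohol and the endo C3 methyl group, two temporary stereocentres that are erased in steps 7 and 8.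

Step 7
Reactants: 13 exo alcohol
Product: 14 1-[(1S,2R,4R,5S)-5-methyl-6-oxo-7-oxabicyclo[2.2.1]heptan-2-yl]ethenyl trifluoromethanesulfonate (C2 ketone)
Conditions: Dess–Martin periodinane, NaHCO3, CH2Cl2, 0 °C → rt
Reagents that add atoms: none
Why: Dess–Martin oxidation of a secondary alcohol under buffered, non-enolising conditions, which the vinyl triflate and the ether bridge tolerate.

Step 8
Reactants: 14 bicyclic ketone
Product: 16 1-[(1R,6S)-6-(tert-butyldimethylsilyloxy)-4-methyl-5-oxocyclohex-3-en-1-yl]ethenyl trifluoromethanesulfonate (C1-OTBS trans to C7; C2 enone; C3=C4), via silyl enol ether 15 (not isolated)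
Conditions: TBSOTf (1.3 equiv), Et3N (3 equiv), CH2Cl2, 0 °C → rt
Reagents that add atoms: tert-butyldimethylsilyl trifluoromethanesulfonate, CC(C)(C)[Si](C)(C)OS(=O)(=O)C(F)(F)F
Why: Silyl-triflate/amine-induced β-elimination of a 7-oxanorbornan-2-one (E1cB type), in which enolisation can go only towards C3 because C1 is a bridgehead, silylation of the bridge oxygen makes it a leaving group on C4, and collapse of enol ether 15 relieves the bicyclic strain, creates C3=C4 and leaves the oxygen on C1 as its TBS ether with the C1 and C6 configurations (trans-diequatorial, also the thermodynamic arrangement) untouched.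

Step 9
Reactants: 16 enone triflate
Product: 17 (5S,6S)-6-(tert-butyldimethylsilyloxy)-5-(3-hydroxyprop-1-en-2-yl)-2-methylcyclohex-2-en-1-one
Conditions: Bu3SnCH2OH (1.8 equiv), Pd(PPh3)4 (10 mol %), LiCl (5 equiv), 1,4-dioxane, 90 °C
Reagents that add atoms: (tributylstannyl)methanol, CCCC[Sn](CCCC)(CCCC)CO
Why: Stille cross-coupling of an alkenyl triflate with a hydroxymethylstannane on zerovalent palladium, LiCl assisting triflate–chloride exchange, forms C7–C9 under neutral conditions that spare the enone and the silyl ether and gives the 2-substituted allylic alcohol without any redox adjustment.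

Step 10
Reactants: 17 allylic alcohol
Product: 18 (5R,6S)-6-(tert-butyldimethylsilyloxy)-5-[(2S)-2-(hydroxymethyl)oxiran-2-yl]-2-methylcyclohex-2-en-1-one
Conditions: Ti(O-i-Pr)4 (10 mol %), L-(+)-diisopropyl tartrate (13 mol %), t-BuOOH (decane), 4 Å MS, CH2Cl2, −20 °C
Reagents that add atoms: tert-butyl hydroperoxide, CC(C)(C)OO
Why: Sharpless asymmetric epoxidation, a reagent-controlled reaction in which L-(+)-tartrate turns 2-alkylprop-2-en-1-ols into (S)-2-alkylglycidols, sets C7 in the required sense [(7S) here and (7R) once C9 is a carbonyl], while catalytic titanium with sieves limits opening of the 2,2-disubstituted oxirane and the electron-poor ring enone, which has no allylic hydroxyl, is not touched.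

Step 11
Reactants: 18 epoxy alcohol enone
Product: 19 (1S,5R,6S)-6-(tert-butyldimethylsilyloxy)-5-[(2S)-2-(hydroxymethyl)oxiran-2-yl]-2-methylcyclohex-2-en-1-ol (C2-OH on the top face)
Conditions: NaBH4, CeCl3·7H2O, MeOH, −78 °C → −40 °C
Reagents that add atoms: none
Why: Luche 1,2-reduction, in which hydride enters axially from the bottom face of the half-chair whose C1-OTBS and C6 substituents are equatorial and so gives the pseudo-equatorial top-face C2 alcohol (trans to C1–O and cis to C7), the same outcome as carvone to cis-carveol, while oxirane and silyl ether are inert to NaBH4.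

Step 12
Reactants: 19 ring allylic alcohol
Product: 20 (1R,2R,3S,4R,6S)-3-(tert-butyldimethylsilyloxy)-4-[(2S)-2-(hydroxymethyl)oxiran-2-yl]-1-methyl-7-oxabicyclo[4.1.0]heptan-2-ol (C3/C4 oxirane on the top face)
Conditions: VO(acac)2 (5 mol %), t-BuOOH (decane), CH2Cl2, 0 °C → rt
Reagents that add atoms: tert-butyl hydroperoxide, CC(C)(C)OO
Why: Hydroxyl-directed epoxidation of an allylic alcohol, in which the vanadium alkoxide–peroxide formed at the C2 hydroxyl delivers oxygen to C3=C4 on its own (top) face and so sets C3 and C4 cis to the side chain, the face that nucleophilic epoxidation of enone 18 would avoid.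

Step 13
Reactants: 20 bis-epoxy diol
Product: 21 (2R)-2-[(1S,3R,4S,6S)-4-(tert-butyldimethylsilyloxy)-6-methyl-5-oxo-7-oxabicyclo[4.1.0]heptan-3-yl]oxirane-2-carbaldehyde (C2 ketone; C9 aldehyde)
Conditions: Dess–Martin periodinane (3 equiv), NaHCO3, CH2Cl2, 0 °C → rt
Reagents that add atoms: none
Why: Dess–Martin oxidation converts the secondary C2 and the primary C9 alcohols in one operation under buffered conditions that spare both oxiranes, and no stereocentre is endangered because C3 and C7 are quaternary and C1 keeps its equatorial silyloxy group.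

Step 14
Reactants: 21 keto aldehyde; 22 trimethyl[(2-methylbut-3-yn-2-yl)oxy]silane
Product: 25 C9 carbinol (both C9 epimers) bearing the (E)-C10=C11–C12(Me)2OTMS chain on the core of 21, via alkenylzirconocene chloride 23 (not isolated), via alkenyl(methyl)zinc 24 (not isolated)
Conditions: 22 (2.0 equiv), Cp2Zr(H)Cl (1.9 equiv), CH2Cl2, rt; Me2Zn (1.9 equiv, toluene), −65 °C; then 21, 0 °C; water
Reagents that add atoms: none
Why: syn-Hydrozirconation of the terminal alkyne puts the metal on the terminal carbon and fixes the E geometry of C10=C11, and zirconium-to-zinc transmetalation gives an alkenylzinc that undergoes 1,2-addition to aldehydes but not to the hindered C2 ketone, the oxiranes or the silyl ethers, the C9 configuration being irrelevant since it is oxidised in step 15.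

Step 15
Reactants: 25 C9 carbinol
Product: 26 bis-silylated enone (C1-OTBS; C12-OTMS; C9 ketone; otherwise the target skeleton; 1S,3S,4S,6R,7R)
Conditions: Dess–Martin periodinane, NaHCO3, CH2Cl2, 0 °C
Reagents that add atoms: none
Why: Dess–Martin oxidation of the allylic C9 alcohol gives the α,β-unsaturated α′,β′-epoxy ketone without touching the E double bond, both C9 epimers converging on one compound.

Step 16
Reactants: 26 bis-silylated enone
Product: 27 C1,C12-diol (the target lacking its isovaleryl group; 1S,3S,4S,6R,7R)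
Conditions: HF·pyridine, pyridine, THF, 0 °C → rt
Reagents that add atoms: none
Why: Fluoride-mediated desilylation with pyridine-buffered HF removes the tertiary TMS ether and the α-keto-activated secondary TBS ether, while both oxiranes, each deactivated towards acid opening by its adjacent carbonyl group, should survive.

Step 17
Reactants: 27 C1,C12-diol; 28 3-methylbutanoic anhydride
Product: 29 CNP0292003.1 (target)
Conditions: 28 (1.5 equiv), DMAP (10 mol %), pyridine, CH2Cl2, 0 °C
Reagents that add atoms: none
Why: DMAP-catalysed esterification with an anhydride acylates the secondary C1 hydroxyl and leaves the tertiary C12 hydroxyl free for steric reasons, and since no bond to C1 is broken its configuration is retained.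

Compound list
1 | 2-oxazolidinone | O=C1NCCO1 | starting material
2 | acryloyl chloride | C=CC(Cl)=O | starting material
3 | bromomagnesium salt of 2-oxazolidinone (not isolated) | O=C1OCCN1[Mg]Br | intermediate
4 | 3-acryloyl-1,3-oxazolidin-2-one | C=CC(=O)N1CCOC1=O | intermediate
5 | 3-methylfuran | Cc1ccoc1 | starting material
6 | 3-[(1R,2R,4R)-5-methyl-7-oxabicyclo[2.2.1]hept-5-ene-2-carbonyl]-1,3-oxazolidin-2-one (endo) | O1[C@@H]2C=C(C)[C@H]1C[C@H]2C(=O)N1CCOC1=O | intermediate
7 | (1R,2R,4R)-N-methoxy-N,5-dimethyl-7-oxabicyclo[2.2.1]hept-5-ene-2-carboxamide | O1[C@@H]2C=C(C)[C@H]1C[C@H]2C(=O)N(C)OC | intermediate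
8 | bromomagnesium hemiaminal adduct of 7 with MeMgBr (not isolated) | O1[C@@H]2C=C(C)[C@H]1C[C@H]2C(C)(O[Mg]Br)N(C)OC | intermediate
9 | 1-[(1R,2R,4R)-5-methyl-7-oxabicyclo[2.2.1]hept-5-en-2-yl]ethan-1-one | O1[C@@H]2C=C(C)[C@H]1C[C@H]2C(C)=O | intermediate
10 | terminal potassium enolate of 9 (not isolated) | O1[C@@H]2C=C(C)[C@H]1C[C@H]2C(=C)[O-].[K+] | intermediate
11 | 1-[(1R,2R,4R)-5-methyl-7-oxabicyclo[2.2.1]hept-5-en-2-yl]ethenyl triflate | O1[C@@H]2C=C(C)[C@H]1C[C@H]2C(=C)OS(=O)(=O)C(F)(F)F | intermediate
12 | exo C2 B-alkyl-9-BBN adduct of 11 (not isolated) | O1[C@@H]2[C@H](B3C4CCCC3CCC4)[C@@H](C)[C@H]1C[C@H]2C(=C)OS(=O)(=O)C(F)(F)F | intermediate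
13 | 1-[(1S,2R,4R,5R,6R)-6-hydroxy-5-methyl-7-oxabicyclo[2.2.1]heptan-2-yl]ethenyl triflate | O1[C@@H]2[C@H](O)[C@@H](C)[C@H]1C[C@H]2C(=C)OS(=O)(=O)C(F)(F)F | intermediate
14 | 1-[(1S,2R,4R,5S)-5-methyl-6-oxo-7-oxabicyclo[2.2.1]heptan-2-yl]ethenyl triflate | O1[C@@H]2C(=O)[C@@H](C)[C@H]1C[C@H]2C(=C)OS(=O)(=O)C(F)(F)F | intermediate
15 | C2 TBS enol ether of 14 (not isolated) | O1[C@@H]2C(O[Si](C)(C)C(C)(C)C)=C(C)[C@H]1C[C@H]2C(=C)OS(=O)(=O)C(F)(F)F | intermediate
16 | 1-[(1R,6S)-6-(tert-butyldimethylsilyloxy)-4-methyl-5-oxocyclohex-3-en-1-yl]ethenyl triflate | CC(C)(C)[Si](C)(C)O[C@@H]1C(=O)C(C)=CC[C@H]1C(=C)OS(=O)(=O)C(F)(F)F | intermediate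
17 | (5S,6S)-6-(tert-butyldimethylsilyloxy)-5-(3-hydroxyprop-1-en-2-yl)-2-methylcyclohex-2-en-1-one | CC(C)(C)[Si](C)(C)O[C@@H]1C(=O)C(C)=CC[C@H]1C(=C)CO | intermediate
18 | (5R,6S)-6-(tert-butyldimethylsilyloxy)-5-[(2S)-2-(hydroxymethyl)oxiran-2-yl]-2-methylcyclohex-2-en-1-one | CC(C)(C)[Si](C)(C)O[C@@H]1C(=O)C(C)=CC[C@H]1[C@]1(CO)CO1 | intermediate
19 | (1S,5R,6S)-6-(tert-butyldimethylsilyloxy)-5-[(2S)-2-(hydroxymethyl)oxiran-2-yl]-2-methylcyclohex-2-en-1-ol | CC(C)(C)[Si](C)(C)O[C@@H]1[C@@H](O)C(C)=CC[C@H]1[C@]1(CO)CO1 | intermediate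
20 | (1R,2R,3S,4R,6S)-3-(tert-butyldimethylsilyloxy)-4-[(2S)-2-(hydroxymethyl)oxiran-2-yl]-1-methyl-7-oxabicyclo[4.1.0]heptan-2-ol | CC(C)(C)[Si](C)(C)O[C@@H]1[C@@H](O)[C@@]2(C)O[C@H]2C[C@H]1[C@]1(CO)CO1 | intermediate
21 | (2R)-2-[(1S,3R,4S,6S)-4-(tert-butyldimethylsilyloxy)-6-methyl-5-oxo-7-oxabicyclo[4.1.0]heptan-3-yl]oxirane-2-carbaldehyde | CC(C)(C)[Si](C)(C)O[C@@H]1C(=O)[C@@]2(C)O[C@H]2C[C@H]1[C@]1(C=O)CO1 | intermediate
22 | trimethyl[(2-methylbut-3-yn-2-yl)oxy]silane | C#CC(C)(C)O[Si](C)(C)C | starting material
23 | (E)-alkenyl(chloro)zirconocene from 22, Cp rings drawn σ-bound (not isolated) | C[Si](C)(C)OC(C)(C)/C=C/[Zr](Cl)(C1C=CC=C1)C1C=CC=C1 | intermediate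
24 | (E)-[3-methyl-3-(trimethylsilyloxy)but-1-enyl](methyl)zinc (not isolated) | C[Zn]/C=C/C(C)(C)O[Si](C)(C)C | intermediate
25 | C9 carbinol, both C9 epimers (C1-OTBS, C12-OTMS, C2 ketone, both oxiranes, E alkene) | CC(C)(C)[Si](C)(C)O[C@@H]1C(=O)[C@@]2(C)O[C@H]2C[C@H]1[C@]1(C(O)/C=C/C(C)(C)O[Si](C)(C)C)CO1 | intermediate
26 | bis-silylated enone (C1-OTBS, C12-OTMS, C9 ketone; 1S,3S,4S,6R,7R) | CC(C)(C)[Si](C)(C)O[C@@H]1C(=O)[C@@]2(C)O[C@H]2C[C@H]1[C@]1(C(=O)/C=C/C(C)(C)O[Si](C)(C)C)CO1 | intermediate
27 | C1,C12-diol, the target without its isovaleryl group (1S,3S,4S,6R,7R) | O[C@@H]1C(=O)[C@@]2(C)O[C@H]2C[C@H]1[C@]1(C(=O)/C=C/C(C)(C)O)CO1 | intermediate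
28 | 3-methylbutanoic (isovaleric) anhydride | CC(C)CC(=O)OC(=O)CC(C)C | starting material
29 | CNP0292003.1 (1S,3S,4S,6R,7R; 10E) | CC(C)CC(=O)O[C@@H]1C(=O)[C@@]2(C)O[C@H]2C[C@H]1[C@]1(C(=O)/C=C/C(C)(C)O)CO1 | target

Total steps: 17. Longest linear sequence: 17 steps (1 and 2 to 29); 5, 22 and 28 are bought and enter directly.

Steps most likely to fail

**Step 2.**
- What may go wrong: the methyl group may steer the regiochemistry only weakly, exo addition or conjugate alkylation of the furan may compete, and cycloreversion on the Lewis acid may erode the enantiomeric purity.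
- Fallback: it sets out from 5 and 2 and replaces the chiral catalyst by a covalently bound controller, so that all unwanted isomers become separable diastereomers.
  - Commercial (S)-4-benzyl-2-oxazolidinone is N-acylated with 2 as in step 1 to give (S)-3-acryloyl-4-benzyl-1,3-oxazolidin-2-one F1.
  - Et2AlCl (1.4 equiv, CH2Cl2, −78 °C) chelates this imide, the benzyl group shields one face, and cycloaddition with 5 forms the same C1–C6 and C4–C5 bonds to give the endo (1R,2R,4R) auxiliary adduct F2, which is purified by crystallisation.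
  - The aluminium-amide transamination of step 3 then releases the auxiliary, and the route is rejoined at 7.

**Step 9.**
- What may go wrong: transfer of the hydroxymethyl group from tin may be slow, so that butyl transfer, protodestannylation or thermal decay of the silyloxy enone takes over.
- Fallback: it sets out from 16 and brings in C9 as carbon monoxide at room temperature.
  - Pd(OAc)2, dppp, CO (1 atm), MeOH and Et3N in DMF give methyl 2-[(1S,6S)-6-(tert-butyldimethylsilyloxy)-4-methyl-5-oxocyclohex-3-en-1-yl]acrylate F3.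
  - Excess i-Bu2AlH (CH2Cl2, −78 °C) reduces the ester and, by axial hydride delivery, the enone carbonyl to the bis-allylic diol F4.
  - The tartrate epoxidation of step 10 then acts first on the primary 2-substituted allylic alcohol, and the route is rejoined at 19. Any further hydroxyl-directed epoxidation of the ring alkene only anticipates step 12.

**Step 14.**
- What may go wrong: addition to the α-quaternary aldehyde may be sluggish, methyl transfer from zinc may compete, and the zirconocene by-product may open an oxirane.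
- Fallback: it sets out from 21 and builds C10=C11 by olefin metathesis instead of by alkenyl addition.
  - CH2=CHMgBr (THF, −78 °C) adds the small vinyl group to the aldehyde to give the vinyl carbinol F5.
  - Dess–Martin oxidation gives the vinyl ketone F6.
  - Cross-metathesis with excess 2-methylbut-3-en-2-ol, using the second-generation Hoveyda–Grubbs catalyst (H2IMes)Cl2Ru=CH(2-i-PrOC6H4) in CH2Cl2 at 40 °C, gives the E-configured C1-O-TBS hydroxy enone F7.
  - HF·pyridine as in step 16 then leads back to the route at 27.

Further compounds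
F1 | step 2 | (S)-3-acryloyl-4-benzyl-1,3-oxazolidin-2-one | C=CC(=O)N1[C@@H](Cc2ccccc2)COC1=O
F2 | step 2 | (4S)-4-benzyl-3-[(1R,2R,4R)-5-methyl-7-oxabicyclo[2.2.1]hept-5-ene-2-carbonyl]-1,3-oxazolidin-2-one | O1[C@@H]2C=C(C)[C@H]1C[C@H]2C(=O)N1[C@@H](Cc2ccccc2)COC1=O
F3 | step 9 | methyl 2-[(1S,6S)-6-(tert-butyldimethylsilyloxy)-4-methyl-5-oxocyclohex-3-en-1-yl]acrylate | CC(C)(C)[Si](C)(C)O[C@@H]1C(=O)C(C)=CC[C@H]1C(=C)C(=O)OC
F4 | step 9 | bis-allylic diol (top-face C2-OH, C9-OH, C1-OTBS, C3=C4 and C7=C8) | CC(C)(C)[Si](C)(C)O[C@@H]1[C@@H](O)C(C)=CC[C@H]1C(=C)CO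
F5 | step 14 | vinyl carbinol, both C9 epimers | CC(C)(C)[Si](C)(C)O[C@@H]1C(=O)[C@@]2(C)O[C@H]2C[C@H]1[C@]1(C(O)C=C)CO1
F6 | step 14 | vinyl ketone | CC(C)(C)[Si](C)(C)O[C@@H]1C(=O)[C@@]2(C)O[C@H]2C[C@H]1[C@]1(C(=O)C=C)CO1
F7 | step 14 | C1-O-TBS hydroxy enone | CC(C)(C)[Si](C)(C)O[C@@H]1C(=O)[C@@]2(C)O[C@H]2C[C@H]1[C@]1(C(=O)/C=C/C(C)(C)O)CO1
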